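**Strategy.** Ring A, the thiophene carrying the CH2O ester, is 2,5-disubstituted with hydrogens on C3 and C4. Its four carbons are therefore taken back to a buta-1,3-diyne and its sulfur to sulfide, and this disconnection of both C–S bonds of ring A carries the route. In one operation Na2S·9H2O closes ring A from the diyne arm of a 2,5-dialkynylthiophene (ring B), while the isolated butynyl alkyne stays intact. The precursor is ring B bearing a 4-hydroxybut-1-ynyl group at one α-position and a 5-(triisopropylsilyloxy)penta-1,3-diynyl group at the other, so the two hydroxyls are already differentiated for the final esterifications.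

Key step: step 7

Remark on the chemistry: product 12 is the formal H2S adduct of precursor 10 (C22H30O2SSi to C22H32O2S2Si), so the planned structures are consistent with the target. Intermediate 11 is drawn for sulfide attack at the diyne carbon bearing CH2OTIPS; attack at the thienyl-bearing terminus would converge on the same ring A.

**Step 1**
Reactants: 1 2-bromo-5-iodothiophene; 2 but-3-yn-1-ol
Product: 3 4-(5-bromothiophen-2-yl)but-3-yn-1-ol
Conditions: PdCl2(PPh3)2 (2 mol%), CuI (4 mol%), Et3N, THF, rt
Reagents that add atoms: none
Why: Sonogashira coupling; zerovalent palladium inserts into the C–I bond far faster than into C–Br at room temperature, so only the iodide should be replaced, and the free alcohol is tolerated.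

**Step 2**
Reactants: 3 4-(5-bromothiophen-2-yl)but-3-yn-1-ol; 4 trimethylsilylacetylene
Product: 5 4-[5-(trimethylsilylethynyl)thiophen-2-yl]but-3-yn-1-ol
Conditions: PdCl2(PPh3)2 (5 mol%), CuI (5 mol%), Et3N, THF, 60 °C (sealed tube)
Reagents that add atoms: none
Why: Sonogashira coupling; the α-bromothiophene, activated by the conjugated alkynyl group, should undergo oxidative addition on gentle heating, and the silyl cap prevents a second coupling of the acetylene unit.

**Step 3**
Reactants: 5 4-[5-(trimethylsilylethynyl)thiophen-2-yl]but-3-yn-1-ol
Product: 6 4-(5-ethynylthiophen-2-yl)but-3-yn-1-ol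
Conditions: K2CO3 (0.2 equiv), MeOH, rt
Reagents that add atoms: none
Why: Base-catalysed methanolysis of the alkynyl C–Si bond (protodesilylation) is specific for the trimethylsilyl alkyne and leaves the internal alkyne and the alcohol untouched; 6 would be used directly.

**Step 4**
Reactants: 7 propargyl alcohol
Product: 8 triisopropyl(prop-2-yn-1-yloxy)silane
Conditions: TIPSCl, imidazole, DMF, rt
Reagents that add atoms: triisopropylsilyl chloride, CC(C)[Si](Cl)(C(C)C)C(C)C
Why: Imidazole-promoted silylation of a primary alcohol; the bulky TIPS ether is chosen because it should withstand the aqueous amine of step 6 and the aqueous basic sulfide of step 7.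

**Step 5**
Reactants: 8 triisopropyl(prop-2-yn-1-yloxy)silane
Product: 9 (3-bromoprop-2-yn-1-yloxy)triisopropylsilane
Conditions: NBS, AgNO3 (10 mol%), acetone, rt
Reagents that add atoms: N-bromosuccinimide, O=C1CCC(=O)N1Br
Why: Silver-catalysed electrophilic bromination of a terminal alkyne through its silver acetylide gives the 1-bromoalkyne needed as the electrophilic coupling partner.

**Step 6**
Reactants: 6 4-(5-ethynylthiophen-2-yl)but-3-yn-1-ol; 9 (3-bromoprop-2-yn-1-yloxy)triisopropylsilane
Product: 10 4-[5-(5-triisopropylsilyloxypenta-1,3-diyn-1-yl)thiophen-2-yl]but-3-yn-1-ol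
Conditions: CuCl (5 mol%), NH2OH·HCl (10 mol%), 30% aq n-BuNH2, Et2O, 0 °C → rt
Reagents that add atoms: none
Why: Cadiot–Chodkiewicz coupling of the copper acetylide of the more acidic thienylacetylene with the bromoalkyne should give the unsymmetrical diyne, hydroxylamine keeping copper monovalent so that oxidative homocoupling is suppressed.

**Step 7**
Reactants: 10 4-[5-(5-triisopropylsilyloxypenta-1,3-diyn-1-yl)thiophen-2-yl]but-3-yn-1-ol
Product: 12 4-[5'-(triisopropylsilyloxymethyl)-2,2'-bithiophen-5-yl]but-3-yn-1-ol, via (Z)-enyne thiolate 11 (not isolated)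
Conditions: Na2S·9H2O (3 equiv), degassed DMF, 25 → 60 °C, Ar
Reagents that add atoms: sodium sulfide nonahydrate, [Na+].[Na+].[S-2].O.O.O.O.O.O.O.O.O
Why: Hydrosulfide, formed from Na2S and its water of hydration, should add in anti fashion to a terminal carbon of the conjugated diyne to give the (Z)-enyne thiolate 11, whose sulfur lies cis to the remaining triple bond. That thiolate then attacks the distal carbon of this triple bond in a 5-endo-dig closure, and protonation of the ring carbanion by water gives aromatic ring A, so both C–S bonds are made in one flask. The closest known reaction type is the heteroannulation of 1,4-disubstituted buta-1,3-diynes with Na2S or NaSH to 2,5-disubstituted thiophenes. No stereocentre is formed, and the transient alkene geometry follows from the anti addition. The selectivity needed is chemoselectivity for the diyne over the isolated butynyl alkyne: that alkyne is a poorer acceptor and, lacking a neighbouring triple bond, could add sulfide only reversibly without gaining aromaticity, whereas the diyne adduct is drained irreversibly into the thiophene, and both possible sites of first attack on the diyne converge on one product. The TIPS ether and the free primary alcohol should tolerate the aqueous basic sulfide at this temperature.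

**Step 8**
Reactants: 12 4-[5'-(triisopropylsilyloxymethyl)-2,2'-bithiophen-5-yl]but-3-yn-1-ol
Product: 13 4-[5'-(triisopropylsilyloxymethyl)-2,2'-bithiophen-5-yl]but-3-yn-1-yl 3-methylbutanoate
Conditions: isovaleryl chloride, pyridine, DMAP (cat.), CH2Cl2, 0 °C → rt
Reagents that add atoms: 3-methylbutanoyl chloride (isovaleryl chloride), CC(C)CC(Cl)=O
Why: Nucleophilic acyl substitution of an acid chloride by the primary homopropargylic alcohol, the only free hydroxyl, while the other oxygen stays masked as its TIPS ether.

**Step 9**
Reactants: 13 4-[5'-(triisopropylsilyloxymethyl)-2,2'-bithiophen-5-yl]but-3-yn-1-yl 3-methylbutanoate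
Product: 14 4-[5'-(hydroxymethyl)-2,2'-bithiophen-5-yl]but-3-yn-1-yl 3-methylbutanoate
Conditions: TBAF, AcOH, THF, 0 °C → rt
Reagents that add atoms: none
Why: Fluoride-mediated desilylation driven by the strong Si–F bond, buffered with acetic acid so that the isovalerate is neither cleaved nor transferred to the liberated alkoxide.

**Step 10**
Reactants: 14 4-[5'-(hydroxymethyl)-2,2'-bithiophen-5-yl]but-3-yn-1-yl 3-methylbutanoate
Product: 15 [5'-[4-(3-methylbutanoyloxy)but-1-yn-1-yl]-2,2'-bithiophen-5-yl]methyl 3-methylbut-2-enoate (target)
Conditions: 3-methylbut-2-enoic acid, DCC, DMAP (cat.), CH2Cl2, 0 °C → rt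
Reagents that add atoms: 3-methylbut-2-enoic acid (senecioic acid), CC(C)=CC(=O)O
Why: Steglich esterification under nearly neutral conditions acylates the acid-sensitive thienylmethanol without ionising the thienylmethyl carbon, and avoiding an acid chloride with a trialkylamine limits deconjugation of the senecioyl unit through a vinylketene.

**Compound list**
1 | 2-bromo-5-iodothiophene | Brc1ccc(I)s1 | starting material
2 | but-3-yn-1-ol | C#CCCO | starting material
3 | 4-(5-bromothiophen-2-yl)but-3-yn-1-ol | OCCC#Cc1ccc(Br)s1 | intermediate
4 | trimethylsilylacetylene | C#C[Si](C)(C)C | starting material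
5 | 4-[5-(trimethylsilylethynyl)thiophen-2-yl]but-3-yn-1-ol | C[Si](C)(C)C#Cc1ccc(C#CCCO)s1 | intermediate
6 | 4-(5-ethynylthiophen-2-yl)but-3-yn-1-ol | C#Cc1ccc(C#CCCO)s1 | intermediate
7 | propargyl alcohol (prop-2-yn-1-ol) | C#CCO | starting material
8 | triisopropyl(prop-2-yn-1-yloxy)silane | C#CCO[Si](C(C)C)(C(C)C)C(C)C | intermediate
9 | (3-bromoprop-2-yn-1-yloxy)triisopropylsilane | BrC#CCO[Si](C(C)C)(C(C)C)C(C)C | intermediate
10 | 4-[5-(5-triisopropylsilyloxypenta-1,3-diyn-1-yl)thiophen-2-yl]but-3-yn-1-ol | CC(C)[Si](OCC#CC#Cc1ccc(C#CCCO)s1)(C(C)C)C(C)C | intermediate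
11 | 4-[5-[(3Z)-4-sulfanyl-5-(triisopropylsilyloxy)pent-3-en-1-yn-1-yl]thiophen-2-yl]but-3-yn-1-ol (present as its sodium thiolate, not isolated) | CC(C)[Si](OC/C(S)=C/C#Cc1ccc(C#CCCO)s1)(C(C)C)C(C)C | intermediate
12 | 4-[5'-(triisopropylsilyloxymethyl)-2,2'-bithiophen-5-yl]but-3-yn-1-ol | CC(C)[Si](OCc1ccc(-c2ccc(C#CCCO)s2)s1)(C(C)C)C(C)C | intermediate
13 | 4-[5'-(triisopropylsilyloxymethyl)-2,2'-bithiophen-5-yl]but-3-yn-1-yl 3-methylbutanoate | CC(C)CC(=O)OCCC#Cc1ccc(-c2ccc(CO[Si](C(C)C)(C(C)C)C(C)C)s2)s1 | intermediate
14 | 4-[5'-(hydroxymethyl)-2,2'-bithiophen-5-yl]but-3-yn-1-yl 3-methylbutanoate | CC(C)CC(=O)OCCC#Cc1ccc(-c2ccc(CO)s2)s1 | intermediate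
15 | [5'-[4-(3-methylbutanoyloxy)but-1-yn-1-yl]-2,2'-bithiophen-5-yl]methyl 3-methylbut-2-enoate | CC(C)=CC(=O)OCc1ccc(-c2ccc(C#CCCOC(=O)CC(C)C)s2)s1 | target

**Step count and risks**

Total step count: 10. Longest linear sequence: 8 steps (1 → 3 → 5 → 6 → 10 → 12 → 13 → 14 → 15); steps 4 and 5 form the short side branch to 9.

Steps most likely to fail:

1. Step 7. Sulfide may add to the diyne without ring closure, may also attack the isolated alkyne, or the basic medium may oligomerise the diyne or strip the silyl ether. The fallback brings ring A in preformed by cross-coupling and sets out from bromide 3. Suzuki–Miyaura coupling with commercial (5-formylthiophen-2-yl)boronic acid (Pd(PPh3)4, K2CO3, DME/H2O, 80 °C) should give 5'-(4-hydroxybut-1-yn-1-yl)-2,2'-bithiophene-5-carbaldehyde F1. Acylation with isovaleryl chloride and pyridine in CH2Cl2 should give 4-(5'-formyl-2,2'-bithiophen-5-yl)but-3-yn-1-yl 3-methylbutanoate F2. Reduction of the aldehyde alone with NaBH4 in MeOH/THF at 0 °C returns to the route at 14.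

2. Step 6. Halogen–copper exchange and adventitious oxidation may divert both partners into homocoupled diynes, and the terminal alkyne 6 may decompose in the basic aqueous medium. The fallback dispenses with the bromoalkyne and sets out from 6 together with a fivefold excess of the inexpensive silyl ether 8. An oxidative Glaser–Hay heterocoupling (NiCl2·6H2O and CuI as catalysts, TMEDA, Et3N, THF, air, rt) should give the cross-coupled diyne, which is separable by polarity from the nonpolar homodimer of 8, and the route is rejoined at 10. This fallback makes no new compound (F0).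

3. Step 10. The activated senecioyl species may lose a γ-proton and deliver the deconjugated 3-methylbut-3-enoate, or the electron-rich thienylmethanol may ionise and oligomerise. The fallback activates the alcohol and not the acid and sets out from 14. A Mitsunobu esterification with 3-methylbut-2-enoic acid (PPh3, DIAD, THF, 0 °C) lets the carboxylate displace the oxyphosphonium leaving group at the primary thienylmethyl carbon, so no acyl electrophile prone to vinylketene formation is generated, and the route is rejoined at 15. This fallback makes no new compound (F0).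

**Further compounds**
F1 | step 7 | 5'-(4-hydroxybut-1-yn-1-yl)-2,2'-bithiophene-5-carbaldehyde | O=Cc1ccc(-c2ccc(C#CCCO)s2)s1
F2 | step 7 | 4-(5'-formyl-2,2'-bithiophen-5-yl)but-3-yn-1-yl 3-methylbutanoate | CC(C)CC(=O)OCCC#Cc1ccc(-c2ccc(C=O)s2)s1
F0 | step 6 | none | none
F0 | step 10 | none | none
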